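**Retrosynthetic overview**
- Target ⇐ desilylation and C=O → CH=CH adjustment of the pyran ring ⇐ a cis-fused cyclobuta-indano-chromanone.
- Key disconnection: two bonds of the cyclopentane ring, arene C–CH(cyclobutane) and benzylic CH2–CH(cyclobutane). This gives an aryl triflate with an ortho CH3 and an enantioenriched 4-aryl-3,3-dimethylcyclobutene. Forward: syn carbopalladation, then benzylic C–H palladation and C(sp3)–C(sp3) reductive elimination close the five-membered ring at the CH2–CH bond.
- Enabling feature: the cyclobutane CH that receives the CH2 lies between the quaternary CMe2 carbon and a CH whose hydrogen ends up anti, so the cyclobutyl–palladium species cannot β-eliminate. The arene carbon bearing the cyclobutane lies between the CH3-bearing carbon and the carbon carrying the pyranone C=O, so no ortho aryl C–H exists and only the CH3 is in reach.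
- Cyclobutene ⇐ cyclobutanone ⇐ auxiliary-controlled keteniminium–styrene [2+2]. Aryl triflate ⇐ 2,6-dimethoxytoluene via a symmetric phenol, chromanone annulation, chelation-controlled demethylation and triflation.
- Ring order: pyranone ring and cyclobutane (separate branches), then the cyclopentane (key step), chromene C=C last; the C=O also keeps a competing alkene insertion out of the key step.

Key step: step 11

Assumption: the keteniminium ion of the (S)-2-(methoxymethyl)pyrrolidine amide is taken to give the (R)-cyclobutanone; if the opposite sense is found, the commercial (R)-auxiliary is used and nothing else changes.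

**Route**

Step 1
Reactants: 1 2,6-dimethoxytoluene
Product: 3 3,5-dimethoxy-4-methylphenol, via aryl pinacol boronate 2 (not isolated)
Conditions: [Ir(OMe)(cod)]2 (1.5 mol%), 4,4'-di-tert-butyl-2,2'-bipyridine, B2pin2, THF, 80 °C; then 30% H2O2, aq NaOH, 0 °C → rt
Reagents that add atoms: bis(pinacolato)diboron CC1(C)OB(OC1(C)C)B1OC(C)(C)C(C)(C)O1 (boron of 2); hydrogen peroxide OO (oxygen of 3)
Why: Iridium-catalysed C–H borylation is sterically governed and should occur only at the position flanked by two hydrogens (para to CH3), and oxidation of the C–B bond then gives the phenol (one-pot borylation/oxidation).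

Step 2
Reactants: 3 3,5-dimethoxy-4-methylphenol; 4 3-methylbut-2-enoic acid
Product: 5 5,7-dimethoxy-2,2,6-trimethylchroman-4-one
Conditions: P2O5/MeSO3H (1:10 w/w), 70 °C
Reagents that add atoms: none
Why: Friedel–Crafts acylation ortho to the phenol followed by intramolecular oxa-Michael addition (chromanone annulation) should give one regioisomer because the two ortho positions of 3 are equivalent.

Step 3
Reactants: 5 5,7-dimethoxy-2,2,6-trimethylchroman-4-one
Product: 6 5-hydroxy-7-methoxy-2,2,6-trimethylchroman-4-one
Conditions: BCl3 (1.2 equiv), CH2Cl2, −78 → 0 °C; aq work-up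
Reagents that add atoms: none
Why: BCl3 chelates between the C4 carbonyl and the peri C5 methoxy oxygen, so only this ether should be cleaved (chelation-controlled Lewis acid demethylation) and the C7 methoxy group stays.

Step 4
Reactants: 6 5-hydroxy-7-methoxy-2,2,6-trimethylchroman-4-one
Product: 7 7-methoxy-2,2,6-trimethyl-4-oxochroman-5-yl trifluoromethanesulfonate
Conditions: Tf2O, pyridine, CH2Cl2, 0 °C
Reagents that add atoms: trifluoromethanesulfonic anhydride O=S(=O)(OS(=O)(=O)C(F)(F)F)C(F)(F)F
Why: O-sulfonylation of the only phenol gives the aryl triflate, and enol triflation of the hindered ketone is not expected with pyridine at 0 °C.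

Step 5
Reactants: 8 3,4-dihydroxybenzaldehyde
Product: 9 3,4-bis(triisopropylsilyloxy)benzaldehyde
Conditions: i-Pr3SiCl (2.4 equiv), imidazole, DMF, rt
Reagents that add atoms: chlorotriisopropylsilane CC(C)[Si](Cl)(C(C)C)C(C)C
Why: Silylation of both phenols gives base- and acid-tolerant ethers that can be removed by fluoride at the end without touching the aryl methyl ether or the chromene.

Step 6
Reactants: 9 3,4-bis(triisopropylsilyloxy)benzaldehyde
Product: 10 3,4-bis(triisopropylsilyloxy)styrene
Conditions: Ph3PCH3Br, KOtBu, THF, 0 °C → rt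
Reagents that add atoms: methyltriphenylphosphonium bromide C[P+](c1ccccc1)(c1ccccc1)c1ccccc1.[Br-]
Why: Wittig methylenation of the aldehyde gives the styrene; its terminal carbon becomes the arene-bearing cyclobutane carbon.

Step 7
Reactants: 11 (S)-2-(methoxymethyl)pyrrolidine; 12 2-methylpropanoyl chloride
Product: 13 (S)-1-[2-(methoxymethyl)pyrrolidin-1-yl]-2-methylpropan-1-one
Conditions: Et3N, CH2Cl2, 0 °C → rt
Reagents that add atoms: none
Why: N-acylation of the secondary amine gives the chiral isobutyramide that serves as keteniminium precursor.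

Step 8
Reactants: 13 (S)-1-[2-(methoxymethyl)pyrrolidin-1-yl]-2-methylpropan-1-one; 10 3,4-bis(triisopropylsilyloxy)styrene
Product: 16 (R)-3-[3,4-bis(triisopropylsilyloxy)phenyl]-2,2-dimethylcyclobutan-1-one, via keteniminium triflate 14 (not isolated), via cyclobutaniminium triflate 15 (not isolated)
Conditions: Tf2O (1.1 equiv), 2,4,6-collidine (1.2 equiv), ClCH2CH2Cl, −25 °C → rt; then 10, 60 °C; then aq NaHCO3, 40 °C
Reagents that add atoms: trifluoromethanesulfonic anhydride O=S(=O)(OS(=O)(=O)C(F)(F)F)C(F)(F)F (triflate counter-ion of 14 and 15); water O (carbonyl oxygen of 16)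
Why: Keteniminium–alkene [2+2] cycloaddition, in which the iminium carbon bonds to the terminal CH2 of the styrene and the CMe2 carbon to the benzylic carbon; the CH2OMe-bearing stereocentre of the auxiliary shields one face of the keteniminium C=C and so sets the aryl-bearing stereocentre, and hydrolysis frees the ketone and the auxiliary.

Step 9
Reactants: 16 (R)-3-[3,4-bis(triisopropylsilyloxy)phenyl]-2,2-dimethylcyclobutan-1-one
Product: 17 (R)-3-[3,4-bis(triisopropylsilyloxy)phenyl]-4,4-dimethylcyclobut-1-en-1-yl trifluoromethanesulfonate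
Conditions: KN(SiMe3)2, THF, −78 °C; PhNTf2, −78 → 0 °C; cold 0.5 M HCl work-up
Reagents that add atoms: N-phenylbis(trifluoromethanesulfonimide) O=S(=O)(N(c1ccccc1)S(=O)(=O)C(F)(F)F)C(F)(F)F
Why: Kinetic enolisation can occur only at the single α-CH2 group, and O-triflation of the enolate fixes the double bond there; the β stereocentre is not enolisable and is kept.

Step 10
Reactants: 17 (R)-3-[3,4-bis(triisopropylsilyloxy)phenyl]-4,4-dimethylcyclobut-1-en-1-yl trifluoromethanesulfonate
Product: 18 (S)-4-[3,4-bis(triisopropylsilyloxy)phenyl]-3,3-dimethylcyclobut-1-ene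
Conditions: Pd(OAc)2 (5 mol%), PPh3 (10 mol%), HCO2H, Bu3N, DMF, 40 °C
Reagents that add atoms: none
Why: Palladium-catalysed formate reduction of an alkenyl triflate (oxidative addition, formate-to-hydride exchange with loss of CO2, C–H reductive elimination) replaces OTf by H without moving the double bond.

Step 11
Reactants: 7 7-methoxy-2,2,6-trimethyl-4-oxochroman-5-yl trifluoromethanesulfonate; 18 (S)-4-[3,4-bis(triisopropylsilyloxy)phenyl]-3,3-dimethylcyclobut-1-ene
Product: 19 cis-fused cyclobuta-indano-chromanone (2S,2aR,7aS in cyclobuta[a]indene numbering; full description in the compound list)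
Conditions: Pd(OAc)2 (10 mol%), PCy3·HBF4 (20 mol%), cesium pivalate (2.5 equiv), toluene, 70 °C, then 110 °C
Reagents that add atoms: none
Why: Proposed new method: zerovalent palladium inserts into the aryl–OTf bond of 7, the arylpalladium pivalate adds syn across the strained alkene of 18 (aryl to the alkene carbon next to the aryl-bearing CH, palladium to the carbon next to CMe2), pivalate-assisted concerted metalation–deprotonation of the ortho CH3 gives a six-membered palladacycle, and C(sp3)–C(sp3) reductive elimination forms the CH2–cyclobutane bond. The closest known reaction type is the palladium-catalysed [3+2] annulation of ortho-methylaryl halides with norbornene through benzylic C–H activation, together with pivalate-assisted C(sp3)–H activation of benzylic methyl groups; what is new is the cyclobutene partner. The cyclopentane ring is closed by this reductive elimination (contraction of the six-membered palladacycle; overall a formal [3+2] annulation of the aryl–CH2 unit onto the two alkene carbons). Both new stereocentres come from the syn carbopalladation and are kept because C–H palladation and reductive elimination proceed with retention, which fixes the cis ring fusion, and their absolute sense is set by the existing aryl-bearing stereocentre, since the metal must approach the alkene face anti to that aryl group. The step needs (a) one regiochemistry of insertion, secured sterically because the di-ortho-substituted aryl group avoids the alkene carbon next to CMe2, (b) a cyclobutylpalladium species that cannot undergo β-hydride elimination, secured by the quaternary CMe2 carbon on one side and the anti C–H on the other, and (c) C–H cleavage at the CH3 group only, secured because the other ortho position carries the pyranone carbonyl carbon and the neopentyl-type α-CH2 of the chromanone would need a seven-membered palladacycle. Insertion is run at 70 °C before heating to 110 °C so that thermal electrocyclic opening of 18 should not compete.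

Step 12
Reactants: 19 cis-fused cyclobuta-indano-chromanone
Product: 21 bis(triisopropylsilyl) ether of the target, via chroman-4-ol 20 (not isolated)
Conditions: NaBH4, MeOH/THF, 0 °C → rt; then p-TsOH·H2O (10 mol%), toluene, 70 °C
Reagents that add atoms: none
Why: Hydride reduction of the aryl ketone followed by acid-catalysed E1 dehydration, through a benzylic cation stabilised by the ortho ring oxygen and the para methoxy group, gives the 2H-chromene; the transient carbinol centre is destroyed again and no other stereocentre is touched.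

Step 13
Reactants: 21 bis(triisopropylsilyl) ether of the target
Product: 22 CNP0207533.1
Conditions: Bu4NF, AcOH, THF, 0 °C, degassed
Reagents that add atoms: none
Why: Fluoride-mediated cleavage of the two aryl silyl ethers frees the catechol, with acetic acid buffering the catecholate against air oxidation.

**Compound list**
1 | 2,6-dimethoxytoluene | COc1cccc(OC)c1C | starting material
2 | 2-(3,5-dimethoxy-4-methylphenyl)-4,4,5,5-tetramethyl-1,3,2-dioxaborolane | COc1cc(B2OC(C)(C)C(C)(C)O2)cc(OC)c1C | intermediate
3 | 3,5-dimethoxy-4-methylphenol | COc1cc(O)cc(OC)c1C | intermediate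
4 | 3-methylbut-2-enoic acid | CC(C)=CC(=O)O | starting material
5 | 5,7-dimethoxy-2,2,6-trimethylchroman-4-one | COc1cc2OC(C)(C)CC(=O)c2c(OC)c1C | intermediate
6 | 5-hydroxy-7-methoxy-2,2,6-trimethylchroman-4-one | COc1cc2OC(C)(C)CC(=O)c2c(O)c1C | intermediate
7 | 7-methoxy-2,2,6-trimethyl-4-oxochroman-5-yl trifluoromethanesulfonate | COc1cc2OC(C)(C)CC(=O)c2c(OS(=O)(=O)C(F)(F)F)c1C | intermediate
8 | 3,4-dihydroxybenzaldehyde | O=Cc1ccc(O)c(O)c1 | starting material
9 | 3,4-bis(triisopropylsilyloxy)benzaldehyde | O=Cc1ccc(O[Si](C(C)C)(C(C)C)C(C)C)c(O[Si](C(C)C)(C(C)C)C(C)C)c1 | intermediate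
10 | 3,4-bis(triisopropylsilyloxy)styrene | C=Cc1ccc(O[Si](C(C)C)(C(C)C)C(C)C)c(O[Si](C(C)C)(C(C)C)C(C)C)c1 | intermediate
11 | (S)-2-(methoxymethyl)pyrrolidine | COC[C@@H]1CCCN1 | starting material
12 | 2-methylpropanoyl chloride | CC(C)C(Cl)=O | starting material
13 | (S)-1-[2-(methoxymethyl)pyrrolidin-1-yl]-2-methylpropan-1-one | COC[C@@H]1CCCN1C(=O)C(C)C | intermediate
14 | (S)-2-(methoxymethyl)-1-(2-methylprop-1-en-1-ylidene)pyrrolidinium triflate | COC[C@@H]1CCC[N+]1=C=C(C)C.[O-]S(=O)(=O)C(F)(F)F | intermediate
15 | (2S)-1-[(3R)-3-[3,4-bis(triisopropylsilyloxy)phenyl]-2,2-dimethylcyclobutylidene]-2-(methoxymethyl)pyrrolidinium triflate | COC[C@@H]1CCC[N+]1=C2C[C@H](c3ccc(O[Si](C(C)C)(C(C)C)C(C)C)c(O[Si](C(C)C)(C(C)C)C(C)C)c3)C2(C)C.[O-]S(=O)(=O)C(F)(F)F | intermediate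
16 | (R)-3-[3,4-bis(triisopropylsilyloxy)phenyl]-2,2-dimethylcyclobutan-1-one | O=C1C[C@H](c2ccc(O[Si](C(C)C)(C(C)C)C(C)C)c(O[Si](C(C)C)(C(C)C)C(C)C)c2)C1(C)C | intermediate
17 | (R)-3-[3,4-bis(triisopropylsilyloxy)phenyl]-4,4-dimethylcyclobut-1-en-1-yl trifluoromethanesulfonate | O=S(=O)(OC1=C[C@H](c2ccc(O[Si](C(C)C)(C(C)C)C(C)C)c(O[Si](C(C)C)(C(C)C)C(C)C)c2)C1(C)C)C(F)(F)F | intermediate
18 | (S)-4-[3,4-bis(triisopropylsilyloxy)phenyl]-3,3-dimethylcyclobut-1-ene | C1=C[C@H](c2ccc(O[Si](C(C)C)(C(C)C)C(C)C)c(O[Si](C(C)C)(C(C)C)C(C)C)c2)C1(C)C | intermediate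
19 | (2S,2aR,7aS)-2-[3,4-bis(triisopropylsilyloxy)phenyl]-6-methoxy-1,1-dimethyl-2,2a,7,7a-tetrahydro-1H-cyclobuta[a]indene carrying a 2,2-dimethyl-2,3-dihydropyran-4-one ring fused at C3 (C=O carbon) and C4 (ring O); cis ring fusion, the two aryl groups trans | COc1cc2c(c3c1C[C@H]1[C@@H]3[C@H](c3ccc(O[Si](C(C)C)(C(C)C)C(C)C)c(O[Si](C(C)C)(C(C)C)C(C)C)c3)C1(C)C)C(=O)CC(C)(C)O2 | intermediate
20 | chroman-4-ol of 19 (C=O reduced to CHOH, both epimers at the carbinol carbon) | COc1cc2c(c3c1C[C@H]1[C@@H]3[C@H](c3ccc(O[Si](C(C)C)(C(C)C)C(C)C)c(O[Si](C(C)C)(C(C)C)C(C)C)c3)C1(C)C)C(O)CC(C)(C)O2 | intermediate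
21 | bis(triisopropylsilyl) ether of the target: as 19, but with a 2,2-dimethyl-2H-pyran ring (CH=CH) in place of the pyranone | COc1cc2c(c3c1C[C@H]1[C@@H]3[C@H](c3ccc(O[Si](C(C)C)(C(C)C)C(C)C)c(O[Si](C(C)C)(C(C)C)C(C)C)c3)C1(C)C)C=CC(C)(C)O2 | intermediate
22 | CNP0207533.1: (2S,2aR,7aS)-2-(3,4-dihydroxyphenyl)-6-methoxy-1,1-dimethyl-cyclobuta[a]indane fused with a 2,2-dimethyl-2H-pyran at C3/C4 | COc1cc2c(c3c1C[C@H]1[C@@H]3[C@H](c3ccc(O)c(O)c3)C1(C)C)C=CC(C)(C)O2 | target

**Step count and risks**

Total step count: 13. Longest linear sequence: 8 steps (steps 5, 6, 8, 9, 10, 11, 12, 13, from 3,4-dihydroxybenzaldehyde).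

Steps most likely to fail:

1. Step 11 (proposed new method). What may go wrong: after carbopalladation the cyclobutylpalladium intermediate may be protonated before the slow benzylic C–H palladation; 18 may also open thermally, or insert the other way round and then undergo β-hydride elimination. The fallback uses known reactions and closes the ring by 1,2-addition of a cyclobutyl–rhodium bond to an aldehyde instead of C–H cleavage. It sets out from 7. Wohl–Ziegler bromination of the only benzylic CH3 (NBS, AIBN, PhCF3, 80 °C) should give 6-(bromomethyl)-7-methoxy-2,2-dimethyl-4-oxochroman-5-yl trifluoromethanesulfonate F1. Oxidation with N-methylmorpholine N-oxide (MeCN, rt) should give 6-formyl-7-methoxy-2,2-dimethyl-4-oxochroman-5-yl trifluoromethanesulfonate F2. Miyaura borylation (B2pin2, Pd(dppf)Cl2, KOAc, dioxane, 90 °C) should give 7-methoxy-2,2-dimethyl-4-oxo-5-(4,4,5,5-tetramethyl-1,3,2-dioxaborolan-2-yl)chroman-6-carbaldehyde F3. Rhodium-catalysed arylative annulation of F3 with 18 ([Rh(OH)(cod)]2, K3PO4, dioxane/H2O, 60 °C) should then give the indanol of 19 (19 with OH on the indane CH2 carbon, both epimers there) F4 with the same cis fusion. This step combines two established reactivities: syn carbometalation of cyclobutenes by arylboron reagents, here anti to the aryl group, and intramolecular addition of the alkyl–rhodium bond to an ortho carbonyl group as in annulations of ortho-carbonyl arylboron reagents with strained alkenes. Ionic deoxygenation of the oxygen-stabilised benzylic alcohol (Et3SiH, CF3CO2H, CH2Cl2, 0 °C) comes back to the route at 19.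

2. Step 8. What may go wrong: the auxiliary may discriminate the two faces of the keteniminium ion poorly, or the electron-rich styrene may oligomerise under the cationic conditions faster than it cycloadds. The fallback replaces auxiliary control by resolution. It sets out from 10. The achiral tetramethylketeniminium ion from commercial 1-chloro-N,N,2-trimethylprop-1-en-1-amine and ZnCl2 (CH2Cl2, rt, no triflic anhydride) should add to 10 to give racemic N-[3-[3,4-bis(triisopropylsilyloxy)phenyl]-2,2-dimethylcyclobutylidene]-N-methylmethanaminium chloride F5. Hydrolysis (aq NaOH) should give racemic 3-[3,4-bis(triisopropylsilyloxy)phenyl]-2,2-dimethylcyclobutan-1-one F6. Separation of its enantiomers by preparative chromatography on a chiral stationary phase comes back to the route at 16.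

3. Step 10. What may go wrong: a palladium hydride may re-add to the product and move the ring double bond into conjugation with the aryl group or reduce it further, and the strained alkene may be lost on prolonged heating. The fallback is a Shapiro reaction, with no transition metal or hydride source. It sets out from 16. Condensation with 2,4,6-triisopropylbenzenesulfonohydrazide (THF, rt) should give N'-[(3R)-3-[3,4-bis(triisopropylsilyloxy)phenyl]-2,2-dimethylcyclobutylidene]-2,4,6-triisopropylbenzenesulfonohydrazide F7. n-BuLi (2.2 equiv, THF/TMEDA, −78 → 0 °C) removes the N–H and one hydrogen of the only α-CH2 group, and loss of sulfinate and N2 should give [(3R)-3-[3,4-bis(triisopropylsilyloxy)phenyl]-4,4-dimethylcyclobut-1-en-1-yl]lithium F8. Quenching with water comes back to the route at 18, with the double bond fixed between the former carbonyl carbon and the former CH2.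

Further compounds
F1 | step 11 | 6-(bromomethyl)-7-methoxy-2,2-dimethyl-4-oxochroman-5-yl trifluoromethanesulfonate | COc1cc2OC(C)(C)CC(=O)c2c(OS(=O)(=O)C(F)(F)F)c1CBr
F2 | step 11 | 6-formyl-7-methoxy-2,2-dimethyl-4-oxochroman-5-yl trifluoromethanesulfonate | COc1cc2OC(C)(C)CC(=O)c2c(OS(=O)(=O)C(F)(F)F)c1C=O
F3 | step 11 | 7-methoxy-2,2-dimethyl-4-oxo-5-(4,4,5,5-tetramethyl-1,3,2-dioxaborolan-2-yl)chroman-6-carbaldehyde | COc1cc2OC(C)(C)CC(=O)c2c(B3OC(C)(C)C(C)(C)O3)c1C=O
F4 | step 11 | indanol of 19 (OH on the indane CH2 carbon, both epimers at that carbon) | COc1cc2c(c3c1C(O)[C@H]1[C@@H]3[C@H](c3ccc(O[Si](C(C)C)(C(C)C)C(C)C)c(O[Si](C(C)C)(C(C)C)C(C)C)c3)C1(C)C)C(=O)CC(C)(C)O2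
F5 | step 8 | racemic N-[3-[3,4-bis(triisopropylsilyloxy)phenyl]-2,2-dimethylcyclobutylidene]-N-methylmethanaminium chloride | C[N+](C)=C1CC(c2ccc(O[Si](C(C)C)(C(C)C)C(C)C)c(O[Si](C(C)C)(C(C)C)C(C)C)c2)C1(C)C.[Cl-]
F6 | step 8 | racemic 3-[3,4-bis(triisopropylsilyloxy)phenyl]-2,2-dimethylcyclobutan-1-one | O=C1CC(c2ccc(O[Si](C(C)C)(C(C)C)C(C)C)c(O[Si](C(C)C)(C(C)C)C(C)C)c2)C1(C)C
F7 | step 10 | N'-[(3R)-3-[3,4-bis(triisopropylsilyloxy)phenyl]-2,2-dimethylcyclobutylidene]-2,4,6-triisopropylbenzenesulfonohydrazide | CC(C)c1cc(C(C)C)c(S(=O)(=O)NN=C2C[C@H](c3ccc(O[Si](C(C)C)(C(C)C)C(C)C)c(O[Si](C(C)C)(C(C)C)C(C)C)c3)C2(C)C)c(C(C)C)c1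
F8 | step 10 | [(3R)-3-[3,4-bis(triisopropylsilyloxy)phenyl]-4,4-dimethylcyclobut-1-en-1-yl]lithium | [Li]C1=C[C@H](c2ccc(O[Si](C(C)C)(C(C)C)C(C)C)c(O[Si](C(C)C)(C(C)C)C(C)C)c2)C1(C)C
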